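The route rests on disconnecting the C1–C10 bond of ring A. Quaternary C10, with its methyl, lies 1,4 across ring A from the C3 oxygen. A tertiary C10 radical, made by hydrogen-atom transfer to an exocyclic methylidene on ring B, can therefore add 6-endo to the terminal carbon C1 of a C1=C2–C3(=O) vinyl ketone. One operation forms the C1–C10 bond, the C10 methyl, ring A and the trans fusion. The precursor is a ring B cyclohexane (C8 ketone masked as dioxolane, C10 as C=CH2) whose C5 carries the silyl-protected C4 tertiary carbinol bearing the vinyl ketone. C4 and C5 come from a catalytic asymmetric pyruvate aldol.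

Key step: step 7

Remark: decalins are numbered as in eudesmanes (ring A = C1–C5, C10; ring B = C5–C10; methyls on C4 and C10; C11–C13 on C7), and 1,4-dioxaspiro[4.5]decan-7-one and (R)-2-methylbutanoic acid are taken as purchasable.

**Route**

Step 1
Reactants: 1 1,4-dioxaspiro[4.5]decan-7-one
Product: 2 trimethyl(1,4-dioxaspiro[4.5]dec-7-en-7-yloxy)silane
Conditions: LiN(i-Pr)2 (commercial solution), THF, −78 °C; Me3SiCl, −78 °C → rt
Reagents that add atoms: chlorotrimethylsilane, C[Si](C)(C)Cl
Why: Kinetic enolisation with the hindered lithium amide should occur at the α-methylene remote from the fully substituted ketal carbon (the future C5), and O-silylation traps that enolate (kinetic silyl enol ether formation), so the future C8 ketone is masked from the outset and ring B never has to be ketalised next to a stereocentre.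

Step 2
Reactants: 2 trimethyl(1,4-dioxaspiro[4.5]dec-7-en-7-yloxy)silane; 3 methyl pyruvate
Product: 5 methyl (2S)-2-hydroxy-2-[(8S)-7-oxo-1,4-dioxaspiro[4.5]decan-8-yl]propanoate, via trimethylsilyl ether 4 (not isolated)
Conditions: Cu(OTf)2 (10 mol%), (S,S)-t-Bu-box (11 mol%), THF, −78 °C; then citric acid, MeOH, 0 °C
Reagents that add atoms: none
Why: Catalytic enantioselective Mukaiyama aldol addition: the bis(oxazoline) complex of divalent copper chelates methyl pyruvate and one tert-butyl group screens the re face of the keto group, so the enol silane should add to the si face (target C4 becomes S) through the open transition state that gives syn adducts from α-substituted enol silanes (target C5 becomes S), and mild acidic methanolysis removes the transferred silyl group without touching the dioxolane.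

Step 3
Reactants: 5 methyl (2S)-2-hydroxy-2-[(8S)-7-oxo-1,4-dioxaspiro[4.5]decan-8-yl]propanoate
Product: 6 methyl (2S)-2-[(8S)-7-oxo-1,4-dioxaspiro[4.5]decan-8-yl]-2-(triethylsilyloxy)propanoate
Conditions: Et3SiOTf, 2,6-lutidine, CH2Cl2, −78 → 0 °C
Reagents that add atoms: triethylsilyl trifluoromethanesulfonate, CC[Si](CC)(CC)OS(=O)(=O)C(F)(F)F
Why: Silylation of a tertiary alcohol with a silyl triflate and a hindered pyridine base is fast at low temperature, blocks retro-aldol cleavage of the β-hydroxy ketone in later steps and touches no stereocentre.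

Step 4
Reactants: 6 methyl (2S)-2-[(8S)-7-oxo-1,4-dioxaspiro[4.5]decan-8-yl]-2-(triethylsilyloxy)propanoate
Product: 7 methyl (2S)-2-[(8R)-7-methylidene-1,4-dioxaspiro[4.5]decan-8-yl]-2-(triethylsilyloxy)propanoate
Conditions: Cp2Ti(μ-Cl)(μ-CH2)AlMe2 (Tebbe reagent), pyridine, THF/toluene, −40 → 0 °C
Reagents that add atoms: Tebbe reagent Cp2Ti(μ-Cl)(μ-CH2)AlMe2, C[Al-]1(C)C[Ti]([Cl+]1)(C2C=CC=C2)C3C=CC=C3
Why: Tebbe methylenation through Cp2Ti=CH2 and an oxatitanacyclobutane is non-basic, so it should neither epimerise the α-stereocentre nor open the β-ketal by elimination, and at low temperature it takes the ketone before the hindered ester; the ring descriptor changes from S to R by priority only.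

Step 5
Reactants: 7 methyl (2S)-2-[(8R)-7-methylidene-1,4-dioxaspiro[4.5]decan-8-yl]-2-(triethylsilyloxy)propanoate
Product: 8 (2S)-N-methoxy-N-methyl-2-[(8R)-7-methylidene-1,4-dioxaspiro[4.5]decan-8-yl]-2-(triethylsilyloxy)propanamide
Conditions: MeNH(OMe)·HCl, i-PrMgCl, THF, −20 → 20 °C
Reagents that add atoms: N,O-dimethylhydroxylamine hydrochloride, CNOC.Cl
Why: Aminolysis of the methyl ester by the small magnesium amide ClMgN(OMe)Me formed in the flask (Weinreb amide formation) should proceed with excess reagent despite the quaternary α-carbon, which has no hydrogen and so cannot epimerise.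

Step 6
Reactants: 8 (2S)-N-methoxy-N-methyl-2-[(8R)-7-methylidene-1,4-dioxaspiro[4.5]decan-8-yl]-2-(triethylsilyloxy)propanamide; 9 vinylmagnesium bromide
Product: 10 (4S)-4-[(8R)-7-methylidene-1,4-dioxaspiro[4.5]decan-8-yl]-4-(triethylsilyloxy)pent-1-en-3-one
Conditions: THF, 0 °C; inverse quench into cold aq. citric acid
Reagents that add atoms: none
Why: Weinreb ketone synthesis: the Grignard reagent adds once because the magnesium chelate of the tetrahedral adduct survives until the quench, and the cold acidic inverse quench keeps the liberated N,O-dimethylhydroxylamine protonated so that it cannot add to the new vinyl ketone.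

Step 7
Reactants: 10 (4S)-4-[(8R)-7-methylidene-1,4-dioxaspiro[4.5]decan-8-yl]-4-(triethylsilyloxy)pent-1-en-3-one
Product: 11 (4S,5R,10R)-8,8-ethylenedioxy-4,10-dimethyl-4-(triethylsilyloxy)-trans-decalin-3-one
Conditions: Fe(acac)3 (30 mol%), PhSiH3 (2.5 equiv), EtOH, 60 °C, 0.01 M, Ar
Reagents that add atoms: none
Why: Fe(acac)3 and PhSiH3 in ethanol form a trivalent iron hydride that transfers a hydrogen atom to the terminal CH2 of the electron-rich 1,1-disubstituted alkene, which creates the C10 methyl and a nucleophilic tertiary radical at C10. This radical adds to C1, the unsubstituted β-carbon of the tethered vinyl ketone, and the α-keto radical at C2 is reduced by divalent iron to the enolate and protonated by ethanol; the closest known reaction type is the iron-hydride reductive olefin coupling (intramolecular Giese addition), known also for 6-endo closures that create quaternary carbons. Ring A closes in the 6-endo-trig mode, because C1 is the electrophilic and sterically open terminus, whereas 5-exo attack at C2 would be polarity-mismatched and would leave a primary radical. The new stereocentre C10 is controlled by C5: in a chair-like transition state the C5–C4 bond stays equatorial on ring B and C1 bonds to the face of C10 that makes the new bond equatorial too, so the methyl becomes axial and anti to H5 (trans fusion, 10R), as in radical polyene cyclisations. The step needs hydrogen-atom transfer to the methylidene and not the enone, 6-endo and not 5-exo closure, and trans and not cis fusion; the electron-rich alkene, the terminal enone carbon and the equatorial quaternary C4 tether should secure these, and high dilution suppresses intermolecular addition.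

Step 8
Reactants: 11 (4S,5R,10R)-8,8-ethylenedioxy-4,10-dimethyl-4-(triethylsilyloxy)-trans-decalin-3-one
Product: 13 (3S,4S,5R,10R)-3,4-dihydroxy-4,10-dimethyl-trans-decalin-8-one, via silyl ether alcohol 12 (not isolated)
Conditions: NaBH4, THF/MeOH, −20 → 0 °C; then 2 M HCl (aq), rt
Reagents that add atoms: water, O
Why: Substrate-controlled ketone reduction followed by acetal and silyl ether hydrolysis: borohydride should attack C3 axially on the α face, the equatorial approach from the β side being blocked by the axial 4β-methyl (as in 4,4-disubstituted 3-keto steroids), which gives the equatorial 3β-alcohol (3S), and aqueous HCl then destroys excess hydride before it unmasks the C8 ketone and cleaves the tertiary silyl ether.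

Step 9
Reactants: 13 (3S,4S,5R,10R)-3,4-dihydroxy-4,10-dimethyl-trans-decalin-8-one; 14 (2R)-2-methylbutanoic acid
Product: 15 (3S,4S,5R,10R)-4-hydroxy-4,10-dimethyl-8-oxo-trans-decalin-3-yl (2R)-2-methylbutanoate
Conditions: DCC, DMAP (cat.), CH2Cl2, 0 °C → rt
Reagents that add atoms: none
Why: Steglich esterification: the carbodiimide-activated acid should acylate only the secondary equatorial 3β-hydroxyl, the tertiary 4α-hydroxyl being inert under these conditions, and an α-alkyl acid keeps its configuration at this temperature.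

Step 10
Reactants: 15 (3S,4S,5R,10R)-4-hydroxy-4,10-dimethyl-8-oxo-trans-decalin-3-yl (2R)-2-methylbutanoate
Product: 16 (3S,4S,5R,10R)-4-acetoxy-4,10-dimethyl-8-oxo-trans-decalin-3-yl (2R)-2-methylbutanoate
Conditions: Ac2O, Et3N, DMAP, CH2Cl2, 40 °C
Reagents that add atoms: acetic anhydride, CC(=O)OC(C)=O
Why: DMAP-catalysed acetylation through the N-acetylpyridinium ion is the standard acylation of tertiary alcohols and should convert the equatorial 4α-hydroxyl on gentle warming, the ketone and the C3 ester being inert and no stereocentre affected.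

Step 11
Reactants: 16 (3S,4S,5R,10R)-4-acetoxy-4,10-dimethyl-8-oxo-trans-decalin-3-yl (2R)-2-methylbutanoate; 17 acetone
Product: 18 (3S,4S,5R,10R)-4-acetoxy-7-(2-hydroxypropan-2-yl)-4,10-dimethyl-8-oxo-trans-decalin-3-yl (2R)-2-methylbutanoate (both C7 epimers)
Conditions: LiN(SiMe3)2 (1.05 equiv), THF, −78 °C; acetone, −78 °C; AcOH quench at −78 °C
Reagents that add atoms: none
Why: Kinetic enolisation and aldol addition: the silylamide should remove the most acidic and least hindered proton, at C7 of the ketone (C9 is neopentyl, the ester α-hydrogens are several pK units less acidic and that of the 2-methylbutanoate is tertiary), the lithium enolate adds to acetone, and the cold quench prevents retro-aldol; the C7 centre is uncontrolled and is removed in step 12.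

Step 12
Reactants: 18 (3S,4S,5R,10R)-4-acetoxy-7-(2-hydroxypropan-2-yl)-4,10-dimethyl-8-oxo-trans-decalin-3-yl (2R)-2-methylbutanoate
Product: 20 (3S,4S,5R,10R)-4-acetoxy-8-oxoeudesm-7(11)-en-3-yl (2R)-2-methylbutanoate, via tertiary mesylate 19 (not isolated)
Conditions: MsCl, Et3N, CH2Cl2, 0 °C → rt; then DBU, rt
Reagents that add atoms: none
Why: Aldol dehydration: sulfene-type mesylation of the tertiary hydroxyl and E1cB loss of methanesulfonate through the C8 enolate should give the conjugated isopropylidene ketone, DBU also bringing any isopropenyl isomer into conjugation, while the ester α-hydrogens are far too weakly acidic for these bases and no stereocentre of the product is touched.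

**Compound list**

1 | 1,4-dioxaspiro[4.5]decan-7-one | O=C1CCCC2(C1)OCCO2 | starting material
2 | trimethyl(1,4-dioxaspiro[4.5]dec-7-en-7-yloxy)silane | C[Si](C)(C)OC1=CCCC2(C1)OCCO2 | intermediate
3 | methyl pyruvate | COC(=O)C(C)=O | starting material
4 | methyl (2S)-2-[(8S)-7-oxo-1,4-dioxaspiro[4.5]decan-8-yl]-2-(trimethylsilyloxy)propanoate | COC(=O)[C@@](C)(O[Si](C)(C)C)[C@@H]1CCC2(OCCO2)CC1=O | intermediate (not isolated)
5 | methyl (2S)-2-hydroxy-2-[(8S)-7-oxo-1,4-dioxaspiro[4.5]decan-8-yl]propanoate | COC(=O)[C@@](C)(O)[C@@H]1CCC2(OCCO2)CC1=O | intermediate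
6 | methyl (2S)-2-[(8S)-7-oxo-1,4-dioxaspiro[4.5]decan-8-yl]-2-(triethylsilyloxy)propanoate | COC(=O)[C@@](C)(O[Si](CC)(CC)CC)[C@@H]1CCC2(OCCO2)CC1=O | intermediate
7 | methyl (2S)-2-[(8R)-7-methylidene-1,4-dioxaspiro[4.5]decan-8-yl]-2-(triethylsilyloxy)propanoate | COC(=O)[C@@](C)(O[Si](CC)(CC)CC)[C@@H]1CCC2(OCCO2)CC1=C | intermediate
8 | (2S)-N-methoxy-N-methyl-2-[(8R)-7-methylidene-1,4-dioxaspiro[4.5]decan-8-yl]-2-(triethylsilyloxy)propanamide | CON(C)C(=O)[C@@](C)(O[Si](CC)(CC)CC)[C@@H]1CCC2(OCCO2)CC1=C | intermediate
9 | vinylmagnesium bromide | C=C[Mg]Br | starting material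
10 | (4S)-4-[(8R)-7-methylidene-1,4-dioxaspiro[4.5]decan-8-yl]-4-(triethylsilyloxy)pent-1-en-3-one | C=CC(=O)[C@@](C)(O[Si](CC)(CC)CC)[C@@H]1CCC2(OCCO2)CC1=C | intermediate
11 | (4S,5R,10R)-8,8-ethylenedioxy-4,10-dimethyl-4-(triethylsilyloxy)-trans-decalin-3-one (4α-OSiEt3, 4β-CH3, 5α-H, 10β-CH3) | O=C1CC[C@]2(C)CC3(OCCO3)CC[C@H]2[C@]1(C)O[Si](CC)(CC)CC | intermediate
12 | (3S,4S,5R,10R)-8,8-ethylenedioxy-4,10-dimethyl-4-(triethylsilyloxy)-trans-decalin-3-ol (3β-OH) | O[C@H]1CC[C@]2(C)CC3(OCCO3)CC[C@H]2[C@]1(C)O[Si](CC)(CC)CC | intermediate (not isolated)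
13 | (3S,4S,5R,10R)-3,4-dihydroxy-4,10-dimethyl-trans-decalin-8-one (3β,4α-diol) | O[C@H]1CC[C@]2(C)CC(=O)CC[C@H]2[C@]1(C)O | intermediate
14 | (2R)-2-methylbutanoic acid | CC[C@@H](C)C(=O)O | starting material
15 | (3S,4S,5R,10R)-4-hydroxy-4,10-dimethyl-8-oxo-trans-decalin-3-yl (2R)-2-methylbutanoate | CC[C@@H](C)C(=O)O[C@H]1CC[C@]2(C)CC(=O)CC[C@H]2[C@]1(C)O | intermediate
16 | (3S,4S,5R,10R)-4-acetoxy-4,10-dimethyl-8-oxo-trans-decalin-3-yl (2R)-2-methylbutanoate | CC[C@@H](C)C(=O)O[C@H]1CC[C@]2(C)CC(=O)CC[C@H]2[C@]1(C)OC(C)=O | intermediate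
17 | acetone | CC(C)=O | starting material
18 | (3S,4S,5R,10R)-4-acetoxy-7-(2-hydroxypropan-2-yl)-4,10-dimethyl-8-oxo-trans-decalin-3-yl (2R)-2-methylbutanoate (both C7 epimers) | CC[C@@H](C)C(=O)O[C@H]1CC[C@]2(C)CC(=O)C(C(C)(C)O)C[C@H]2[C@]1(C)OC(C)=O | intermediate
19 | methanesulfonate of 18 at the C11 hydroxyl (both C7 epimers) | CC[C@@H](C)C(=O)O[C@H]1CC[C@]2(C)CC(=O)C(C(C)(C)OS(C)(=O)=O)C[C@H]2[C@]1(C)OC(C)=O | intermediate (not isolated)
20 | (3S,4S,5R,10R)-4-acetoxy-8-oxoeudesm-7(11)-en-3-yl (2R)-2-methylbutanoate (3β-acyloxy, 4α-acetoxy, 5α-H, 10β-CH3) | CC[C@@H](C)C(=O)O[C@H]1CC[C@]2(C)CC(=O)C(=C(C)C)C[C@H]2[C@]1(C)OC(C)=O | target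

**Count and risks**

Total steps: 12. Longest linear sequence: 12 steps (from 1).

Steps most likely to fail:

1. Step 7. The planar C10 radical may close on the wrong face (cis fusion), or the iron hydride may transfer hydrogen to the vinyl ketone and start oligomerisation. The fallback sets out from 7 and comes back at 11. An intermolecular iron-hydride reductive coupling of 7 with methyl acrylate (Fe(acac)3, PhSiH3, EtOH, 60 °C), in which the acrylate should approach the C10 radical anti to the bulky C5 substituent, gives methyl (2S)-2-[(7R,8R)-7-(3-methoxy-3-oxopropyl)-7-methyl-1,4-dioxaspiro[4.5]decan-8-yl]-2-(triethylsilyloxy)propanoate F1. Dieckmann condensation (KOt-Bu, THF), possible only from the C2 methylene onto the non-enolisable C3 ester, closes ring A as methyl (4S,5R,10R)-8,8-ethylenedioxy-4,10-dimethyl-3-oxo-4-(triethylsilyloxy)-trans-decalin-2-carboxylate F2. Krapcho demethoxycarbonylation (LiCl, wet DMSO, 140 °C) then gives 11.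

2. Step 2. Facial discrimination of the chelated pyruvate may be incomplete, the cyclic enol silane may approach in the anti sense, or transient silyl triflate may open the ketal. The fallback sets out from 1 and comes back at 5. The lithium enolate of 1 (LiN(i-Pr)2, THF, −78 °C) is added to methyl pyruvate 3 through a closed six-membered transition state, which gives the aldol as a racemate, that is 5 together with its enantiomer methyl (2R)-2-hydroxy-2-[(8R)-7-oxo-1,4-dioxaspiro[4.5]decan-8-yl]propanoate F3. The anti diastereomer is removed by chromatography and the enantiomers are separated by preparative chromatography on a chiral stationary phase, which returns 5.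

3. Step 11. The amide base may also deprotonate the acetate, the C7 enolate may take up the acetyl group from O4, or the aldol may revert. The fallback sets out from 16 and comes back at 18. Soft enolisation (Me3SiOTf, Et3N, CH2Cl2, 0 °C) gives the C7–C8 silyl enol ether (3S,4S,5R,10R)-4-acetoxy-4,10-dimethyl-8-(trimethylsilyloxy)-trans-octal-7-en-3-yl (2R)-2-methylbutanoate F4. Its Mukaiyama aldol addition to acetone 17 (TiCl4, CH2Cl2, −78 °C) gives 18 without any strong base.

**Further compounds**

F1 | step 7 | methyl (2S)-2-[(7R,8R)-7-(3-methoxy-3-oxopropyl)-7-methyl-1,4-dioxaspiro[4.5]decan-8-yl]-2-(triethylsilyloxy)propanoate | COC(=O)CC[C@]1(C)CC2(OCCO2)CC[C@H]1[C@](C)(O[Si](CC)(CC)CC)C(=O)OC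
F2 | step 7 | methyl (4S,5R,10R)-8,8-ethylenedioxy-4,10-dimethyl-3-oxo-4-(triethylsilyloxy)-trans-decalin-2-carboxylate (C2 epimers) | COC(=O)C1C[C@]2(C)CC3(OCCO3)CC[C@H]2[C@](C)(O[Si](CC)(CC)CC)C1=O
F3 | step 2 | methyl (2R)-2-hydroxy-2-[(8R)-7-oxo-1,4-dioxaspiro[4.5]decan-8-yl]propanoate (enantiomer of 5) | COC(=O)[C@](C)(O)[C@H]1CCC2(OCCO2)CC1=O
F4 | step 11 | (3S,4S,5R,10R)-4-acetoxy-4,10-dimethyl-8-(trimethylsilyloxy)-trans-octal-7-en-3-yl (2R)-2-methylbutanoate | CC[C@@H](C)C(=O)O[C@H]1CC[C@]2(C)CC(O[Si](C)(C)C)=CC[C@H]2[C@]1(C)OC(C)=O
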